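**Assumption:** the L-fructose-derived Shi ketone and a ketoreductase picked from a commercial screening panel are taken as available catalysts; ring positions use 1-benzoxepine numbering (O1, C2 gem-dimethyl, C3 carbinol, C5a/C9a ring fusion, C6 side-chain carbon, C7 tertiary carbinol carbon), with "half A" the C3-acetate half and "half B" the C3-hydroxy half, which is the C7 epimer of half A.

**Retrosynthetic overview**
1. Target ⇐ ketoreductase reduction of the C3 ketone of half B in triacetate 28 ⇐ triol 26 (oxidise the one secondary OH, acetylate the two tertiary OH).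
2. 26 ⇐ central CH2–CH2 bond by Julia–Kocienski olefination of aldehyde 16 (half A) with tetrazolyl sulfone 23 (half B), then hydrogenation.
3. 16 and 23 ⇐ one bicyclic exo-methylene alcohol 10: epoxidation/hydride gives the equatorial tertiary OH (half A), ozonolysis/methyl addition gives the axial tertiary OH (half B).
4. 10 ⇐ acyclic (S,S,S)-diepoxy allylsilane 8 by one Lewis-acid cascade; in each half the oxepane C–O bond forms first, then the cyclohexane, and the halves are joined afterwards.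
5. 8 ⇐ geranyl bromide + methyl acetoacetate; all stereocentres of 8 come from one Shi epoxidation.

**Route to the common bicycle 10**

Step 1
Reactants: 2 methyl acetoacetate; 1 geranyl bromide
Product: 3 methyl (6E)-7,11-dimethyl-3-oxododeca-6,10-dienoate
Conditions: NaH, THF, 0 °C; n-BuLi, 0 °C; then 1, 0 °C → rt; aq. NH4Cl
Reagents that add atoms: none
Why: Weiler dianion alkylation; the γ-carbon of the acetoacetate dianion displaces the allylic bromide by SN2 and the (E)-alkene is untouched.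

Step 2
Reactants: 3 β-keto ester
Product: 4 methyl (2Z,6E)-7,11-dimethyl-3-{[(trifluoromethyl)sulfonyl]oxy}dodeca-2,6,10-trienoate
Conditions: Tf2O, sat. aq. LiOH, toluene, 5 °C
Reagents that add atoms: trifluoromethanesulfonic anhydride, O=S(=O)(OS(=O)(=O)C(F)(F)F)C(F)(F)F
Why: Enol triflation of the lithium-chelated (Z)-enolate; the Z geometry later places the side-chain carbon trans to the ring-forming chain.

Step 3
Reactants: 4 enol triflate ester
Product: 5 (2Z,6E)-1-hydroxy-7,11-dimethyldodeca-2,6,10-trien-3-yl trifluoromethanesulfonate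
Conditions: i-Bu2AlH (2.5 equiv), CH2Cl2, −78 °C; Rochelle salt work-up
Reagents that add atoms: none
Why: Hydride reduction of the conjugated ester to the allylic alcohol; the enol triflate and isolated alkenes are inert at −78 °C.

Step 4
Reactants: 5 allylic alcohol
Product: 6 (2Z,6E)-1-(benzyloxy)-7,11-dimethyldodeca-2,6,10-trien-3-yl trifluoromethanesulfonate
Conditions: BnOC(=NH)CCl3, TfOH (5 mol %), cyclohexane/CH2Cl2, 0 °C → rt
Reagents that add atoms: benzyl 2,2,2-trichloroacetimidate, N=C(OCc1ccccc1)C(Cl)(Cl)Cl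
Why: Acid-catalysed imidate O-benzylation avoids an alkoxide next to the enol triflate; the benzyl ether survives until its planned hydrogenolysis.

Step 5
Reactants: 6 triene
Product: 7 (2Z)-1-(benzyloxy)-5-[(2S,3S)-3-{2-[(2S)-3,3-dimethyloxiran-2-yl]ethyl}-3-methyloxiran-2-yl]pent-2-en-3-yl trifluoromethanesulfonate
Conditions: L-fructose-derived Shi ketone (60 mol %), KHSO5 (as Oxone), K2CO3, Bu4NHSO4, Na2B4O7/Na2EDTA buffer, MeCN/CH2(OMe)2/H2O, 0 °C
Reagents that add atoms: potassium peroxymonosulfate, [K+].[O-]S(=O)(=O)OO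
Why: Shi asymmetric epoxidation; the chiral dioxirane epoxidises both electron-rich trisubstituted alkenes through a spiro transition state to give the (S,S) and (S) epoxides, setting the first stereocentres under catalyst control, while the triflate-bearing alkene is too electron-poor to react.

Step 6
Reactants: 7 diepoxy enol triflate
Product: 8 [(2Z)-4-(benzyloxy)-2-{2-[(2S,3S)-3-{2-[(2S)-3,3-dimethyloxiran-2-yl]ethyl}-3-methyloxiran-2-yl]ethyl}but-2-en-1-yl](trimethyl)silane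
Conditions: Me3SiCH2MgCl, Pd(PPh3)4 (5 mol %), THF, 0 °C → rt
Reagents that add atoms: (trimethylsilyl)methylmagnesium chloride, C[Si](C)(C)C[Mg]Cl
Why: Kumada–Corriu coupling of the alkenyl triflate with retention of geometry gives the 2-substituted allylsilane; trisubstituted epoxides are not opened by the copper-free Grignard reagent at this temperature.

Step 7
Reactants: 8 diepoxy allylsilane
Product: 10 (3S,5aS,6R,9aS)-6-[(benzyloxy)methyl]-2,2,5a-trimethyl-7-methylidenedecahydro-1-benzoxepin-3-ol, via trimethylsilyl ether 9 (not isolated)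
Conditions: Me3SiOTf (0.3 equiv, turned over by silyl transfer), 2,6-di-tert-butyl-4-methylpyridine, CH2Cl2, −78 °C; then K2CO3, MeOH, 0 °C → rt
Reagents that add atoms: none
Why: Lewis-acid bis-epoxide cascade (tandem oxa/carbacyclisation with Sakurai-type allylsilane termination); the internal epoxide oxygen opens the silylated terminal epoxide at its tertiary carbon (oxepane, C3 retained), and the epoxonium is opened with inversion by the allylsilane through a chair transition state, giving the trans ring fusion, the equatorial C6 side chain (from the Z-alkene) and the exocyclic methylene.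

**Half A: aldehyde 16**

Step 8
Reactants: 10 bicyclic alkene
Product: 11 (3S,5aS,6R,7S,9aS)-6-[(benzyloxy)methyl]-2,2,5a-trimethyloctahydro-2H-spiro[1-benzoxepine-7,2'-oxiran]-3-ol (epoxide oxygen equatorial)
Conditions: mCPBA, NaHCO3, CH2Cl2, 0 °C
Reagents that add atoms: 3-chloroperoxybenzoic acid, OOC(=O)c1cccc(Cl)c1
Why: Prilezhaev epoxidation of the only alkene; the peracid attacks from the equatorial side, away from the syn-axial C5a methyl, so the oxygen ends up equatorial (minor epimer removed by chromatography).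

Step 9
Reactants: 11 spiro-epoxide
Product: 12 (3S,5aS,6R,7S,9aS)-6-[(benzyloxy)methyl]-2,2,5a,7-tetramethyldecahydro-1-benzoxepine-3,7-diol
Conditions: LiEt3BH (4 equiv), THF, 0 °C → rt; H2O work-up
Reagents that add atoms: none
Why: SN2 hydride opening at the unhindered epoxide CH2 converts it into the axial methyl and leaves the equatorial tertiary alcohol, the C7 configuration of half A.

Step 10
Reactants: 12 diol
Product: 13 (3S,5aS,6R,7S,9aS)-6-[(benzyloxy)methyl]-7-hydroxy-2,2,5a,7-tetramethyldecahydro-1-benzoxepin-3-yl acetate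
Conditions: Ac2O (1.5 equiv), pyridine, DMAP (5 mol %), CH2Cl2, 0 °C → rt
Reagents that add atoms: acetic anhydride, CC(=O)OC(C)=O
Why: DMAP-catalysed acylation at room temperature is selective for the secondary over the tertiary hydroxyl and installs the only secondary acetate of the target.

Step 11
Reactants: 13 hydroxy acetate
Product: 14 (3S,5aS,6R,7S,9aS)-6-[(benzyloxy)methyl]-2,2,5a,7-tetramethyl-7-[(triethylsilyl)oxy]decahydro-1-benzoxepin-3-yl acetate
Conditions: Et3SiOTf, 2,6-lutidine, CH2Cl2, −40 → 0 °C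
Reagents that add atoms: triethylsilyl trifluoromethanesulfonate, CC[Si](CC)(CC)OS(=O)(=O)C(F)(F)F
Why: Silyl triflate silylation of the tertiary alcohol prevents retro-aldol or elimination once the adjacent aldehyde is made.

Step 12
Reactants: 14 benzyl ether
Product: 15 (3S,5aS,6R,7S,9aS)-6-(hydroxymethyl)-2,2,5a,7-tetramethyl-7-[(triethylsilyl)oxy]decahydro-1-benzoxepin-3-yl acetate
Conditions: H2 (1 atm), Pd(OH)2/C, EtOAc, rt
Reagents that add atoms: none
Why: Hydrogenolysis of the benzyl ether; the acetate and silyl ether are inert and no alkene remains.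

Step 13
Reactants: 15 primary alcohol
Product: 16 (3S,5aS,6S,7S,9aS)-6-formyl-2,2,5a,7-tetramethyl-7-[(triethylsilyl)oxy]decahydro-1-benzoxepin-3-yl acetate
Conditions: Dess–Martin periodinane, NaHCO3, CH2Cl2, 0 °C → rt
Reagents that add atoms: none
Why: Dess–Martin oxidation under buffered conditions; the formyl group stays in the thermodynamically preferred equatorial position, so C6 is not at risk.

**Half B: sulfone 23**

Step 14
Reactants: 10 bicyclic alkene
Product: 18 (3S,5aS,6R,9aS)-6-[(benzyloxy)methyl]-3-hydroxy-2,2,5a-trimethyloctahydro-1-benzoxepin-7(2H)-one, via ozonide 17 (not isolated)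
Conditions: O3, CH2Cl2, −78 °C; then PPh3, −78 °C → rt
Reagents that add atoms: ozone, [O-][O+]=O
Why: Ozonolysis (Criegee mechanism) cleaves the exocyclic methylene to the ketone; the α-stereocentre keeps its equatorial substituent.

Step 15
Reactants: 18 ketone
Product: 19 (3S,5aS,6R,7R,9aS)-6-[(benzyloxy)methyl]-2,2,5a,7-tetramethyldecahydro-1-benzoxepine-3,7-diol
Conditions: MeMgBr (4 equiv), CeCl3 (4 equiv), THF, −78 → −20 °C; aq. NH4Cl
Reagents that add atoms: methylmagnesium bromide, C[Mg]Br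
Why: Organocerium (Imamoto) 1,2-addition; the non-basic methyl nucleophile attacks from the equatorial side because axial attack is blocked by the syn-axial C5a methyl, giving the axial tertiary alcohol (the C7 epimer of half A) without enolisation or β-elimination.

Step 16
Reactants: 19 benzyl ether diol
Product: 20 (3S,5aS,6R,7R,9aS)-6-(hydroxymethyl)-2,2,5a,7-tetramethyldecahydro-1-benzoxepine-3,7-diol
Conditions: H2 (1 atm), Pd(OH)2/C, EtOH/EtOAc, rt
Reagents that add atoms: none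
Why: Hydrogenolysis of the benzyl ether frees the primary alcohol.

Step 17
Reactants: 20 triol
Product: 21 (3S,5aS,6S,7R,9aS)-2,2,5a,7-tetramethyl-6-{[(1-phenyl-1H-tetrazol-5-yl)sulfanyl]methyl}decahydro-1-benzoxepine-3,7-diol
Conditions: 1-phenyl-1H-tetrazole-5-thiol, PPh3, DIAD, THF, 0 °C → rt
Reagents that add atoms: 1-phenyl-1H-tetrazole-5-thiol, Sc1nnnn1-c1ccccc1
Why: Mitsunobu thioetherification occurs only at the primary hydroxyl; the neopentyl secondary and the tertiary hydroxyls do not react.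

Step 18
Reactants: 21 sulfide
Product: 22 (3S,5aS,6S,7R,9aS)-2,2,5a,7-tetramethyl-6-{[(1-phenyl-1H-tetrazol-5-yl)sulfonyl]methyl}decahydro-1-benzoxepine-3,7-diol
Conditions: 30 % H2O2, (NH4)6Mo7O24·4H2O (20 mol %), EtOH, 0 °C → rt
Reagents that add atoms: hydrogen peroxide, OO
Why: Molybdate-catalysed sulfide-to-sulfone oxidation; there is no alkene left to compete.

Step 19
Reactants: 22 sulfone diol
Product: 23 5-({[(3S,5aS,6S,7R,9aS)-2,2,5a,7-tetramethyl-3,7-bis[(triethylsilyl)oxy]decahydro-1-benzoxepin-6-yl]methyl}sulfonyl)-1-phenyl-1H-tetrazole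
Conditions: Et3SiOTf (3 equiv), 2,6-lutidine, CH2Cl2, −78 °C → rt
Reagents that add atoms: triethylsilyl trifluoromethanesulfonate, CC[Si](CC)(CC)OS(=O)(=O)C(F)(F)F
Why: Silyl triflate silylation of both hydroxyls removes acidic protons and blocks a Smiles-type attack of the tertiary alkoxide on the tetrazole during the olefination.

**Union and end game**

Step 20
Reactants: 23 tetrazolyl sulfone (half B); 16 aldehyde (half A)
Product: 24 (3S,5aS,6S,7S,9aS)-6-[(E)-2-{(3S,5aS,6S,7R,9aS)-2,2,5a,7-tetramethyl-3,7-bis[(triethylsilyl)oxy]decahydro-1-benzoxepin-6-yl}ethenyl]-2,2,5a,7-tetramethyl-7-[(triethylsilyl)oxy]decahydro-1-benzoxepin-3-yl acetate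
Conditions: 23 (1.2 equiv), KN(SiMe3)2 (1.25 equiv), DME, −60 °C; then 16, −60 °C → rt; aq. NH4Cl
Reagents that add atoms: none
Why: Julia–Kocienski olefination; the sulfonyl carbanion adds to the aldehyde far faster than to the hindered acetate, and Smiles rearrangement/elimination gives the alkene (mainly E; geometry is irrelevant because it is hydrogenated).

Step 21
Reactants: 24 alkene
Product: 25 the saturated ethane-1,2-diyl-linked compound [half A: C3 acetate and C7 triethylsilyl ether; half B: C3 and C7 triethylsilyl ethers]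
Conditions: H2 (4 atm), Pd/C, EtOAc, rt
Reagents that add atoms: none
Why: Heterogeneous hydrogenation of the disubstituted alkene; no stereocentre is created and the silyl ethers and acetate survive.

Step 22
Reactants: 25 tris(silyl ether)
Product: 26 (3S,5aS,6S,7S,9aS)-6-{2-[(3S,5aS,6S,7R,9aS)-3,7-dihydroxy-2,2,5a,7-tetramethyldecahydro-1-benzoxepin-6-yl]ethyl}-7-hydroxy-2,2,5a,7-tetramethyldecahydro-1-benzoxepin-3-yl acetate
Conditions: HF·pyridine, pyridine, THF, 0 °C → rt
Reagents that add atoms: none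
Why: Fluoride-mediated desilylation under buffered conditions removes all three silyl groups without touching the acetate.

Step 23
Reactants: 26 triol
Product: 27 (3S,5aS,6S,7S,9aS)-7-hydroxy-6-{2-[(5aS,6S,7R,9aS)-7-hydroxy-2,2,5a,7-tetramethyl-3-oxodecahydro-1-benzoxepin-6-yl]ethyl}-2,2,5a,7-tetramethyldecahydro-1-benzoxepin-3-yl acetate
Conditions: Dess–Martin periodinane, NaHCO3, CH2Cl2, 0 °C → rt
Reagents that add atoms: none
Why: Dess–Martin oxidation can only affect the single secondary hydroxyl; the resulting ketone masks that position during the forcing acetylation.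

Step 24
Reactants: 27 keto diol
Product: 28 (3S,5aS,6S,7S,9aS)-7-(acetyloxy)-6-{2-[(5aS,6S,7R,9aS)-7-(acetyloxy)-2,2,5a,7-tetramethyl-3-oxodecahydro-1-benzoxepin-6-yl]ethyl}-2,2,5a,7-tetramethyldecahydro-1-benzoxepin-3-yl acetate
Conditions: Ac2O, Et3N, DMAP (2 equiv), CH2Cl2, 40 °C
Reagents that add atoms: acetic anhydride, CC(=O)OC(C)=O
Why: Steglich-type DMAP acylation acetylates both tertiary alcohols; no other nucleophilic site is present.

Step 25
Reactants: 28 triacetate ketone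
Product: 29 target CNP0169816.2
Conditions: ketoreductase (Prelog-selective, NADPH-dependent), NADP+ (cat.), i-PrOH, KH2PO4/K2HPO4 buffer pH 7.0, DMSO (10 vol %), 30 °C
Reagents that add atoms: none
Why: Enzymatic carbonyl reduction by a ketoreductase (alcohol dehydrogenase class, EC 1.1.1); hydride from NADPH is delivered to the Re face (large α-quaternary side versus small CH2 side) to set the (3S)-carbinol under catalyst control at neutral pH, where the three acetates are not hydrolysed.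

**Compound list**

1 | geranyl bromide, (2E)-1-bromo-3,7-dimethylocta-2,6-diene | CC(C)=CCC/C(C)=C/CBr | starting material
2 | methyl acetoacetate | CC(=O)CC(=O)OC | starting material
3 | methyl (6E)-7,11-dimethyl-3-oxododeca-6,10-dienoate | COC(=O)CC(=O)CC/C=C(\C)CCC=C(C)C | intermediate
4 | methyl (2Z,6E)-7,11-dimethyl-3-{[(trifluoromethyl)sulfonyl]oxy}dodeca-2,6,10-trienoate | COC(=O)/C=C(\OS(=O)(=O)C(F)(F)F)CC/C=C(\C)CCC=C(C)C | intermediate
5 | (2Z,6E)-1-hydroxy-7,11-dimethyldodeca-2,6,10-trien-3-yl trifluoromethanesulfonate | OC/C=C(\OS(=O)(=O)C(F)(F)F)CC/C=C(\C)CCC=C(C)C | intermediate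
6 | (2Z,6E)-1-(benzyloxy)-7,11-dimethyldodeca-2,6,10-trien-3-yl trifluoromethanesulfonate | c1ccccc1COC/C=C(\OS(=O)(=O)C(F)(F)F)CC/C=C(\C)CCC=C(C)C | intermediate
7 | (2Z)-1-(benzyloxy)-5-[(2S,3S)-3-{2-[(2S)-3,3-dimethyloxiran-2-yl]ethyl}-3-methyloxiran-2-yl]pent-2-en-3-yl trifluoromethanesulfonate | c1ccccc1COC/C=C(\OS(=O)(=O)C(F)(F)F)CC[C@@H]1O[C@@]1(C)CC[C@@H]1OC1(C)C | intermediate
8 | [(2Z)-4-(benzyloxy)-2-{2-[(2S,3S)-3-{2-[(2S)-3,3-dimethyloxiran-2-yl]ethyl}-3-methyloxiran-2-yl]ethyl}but-2-en-1-yl](trimethyl)silane | c1ccccc1COC/C=C(\C[Si](C)(C)C)CC[C@@H]1O[C@@]1(C)CC[C@@H]1OC1(C)C | intermediate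
9 | {[(3S,5aS,6R,9aS)-6-[(benzyloxy)methyl]-2,2,5a-trimethyl-7-methylidenedecahydro-1-benzoxepin-3-yl]oxy}(trimethyl)silane | C[Si](C)(C)O[C@H]1CC[C@]2(C)[C@H](CCC(=C)[C@H]2COCc3ccccc3)OC1(C)C | intermediate (not isolated)
10 | (3S,5aS,6R,9aS)-6-[(benzyloxy)methyl]-2,2,5a-trimethyl-7-methylidenedecahydro-1-benzoxepin-3-ol | O[C@H]1CC[C@]2(C)[C@H](CCC(=C)[C@H]2COCc3ccccc3)OC1(C)C | intermediate
11 | (3S,5aS,6R,7S,9aS)-6-[(benzyloxy)methyl]-2,2,5a-trimethyloctahydro-2H-spiro[1-benzoxepine-7,2'-oxiran]-3-ol | O[C@H]1CC[C@]2(C)[C@H](CC[C@]3(OC3)[C@H]2COCc4ccccc4)OC1(C)C | intermediate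
12 | (3S,5aS,6R,7S,9aS)-6-[(benzyloxy)methyl]-2,2,5a,7-tetramethyldecahydro-1-benzoxepine-3,7-diol | O[C@H]1CC[C@]2(C)[C@H](CC[C@](C)(O)[C@H]2COCc3ccccc3)OC1(C)C | intermediate
13 | (3S,5aS,6R,7S,9aS)-6-[(benzyloxy)methyl]-7-hydroxy-2,2,5a,7-tetramethyldecahydro-1-benzoxepin-3-yl acetate | CC(=O)O[C@H]1CC[C@]2(C)[C@H](CC[C@](C)(O)[C@H]2COCc3ccccc3)OC1(C)C | intermediate
14 | (3S,5aS,6R,7S,9aS)-6-[(benzyloxy)methyl]-2,2,5a,7-tetramethyl-7-[(triethylsilyl)oxy]decahydro-1-benzoxepin-3-yl acetate | CC(=O)O[C@H]1CC[C@]2(C)[C@H](CC[C@](C)(O[Si](CC)(CC)CC)[C@H]2COCc3ccccc3)OC1(C)C | intermediate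
15 | (3S,5aS,6R,7S,9aS)-6-(hydroxymethyl)-2,2,5a,7-tetramethyl-7-[(triethylsilyl)oxy]decahydro-1-benzoxepin-3-yl acetate | CC(=O)O[C@H]1CC[C@]2(C)[C@H](CC[C@](C)(O[Si](CC)(CC)CC)[C@H]2CO)OC1(C)C | intermediate
16 | (3S,5aS,6S,7S,9aS)-6-formyl-2,2,5a,7-tetramethyl-7-[(triethylsilyl)oxy]decahydro-1-benzoxepin-3-yl acetate | CC(=O)O[C@H]1CC[C@]2(C)[C@H](CC[C@](C)(O[Si](CC)(CC)CC)[C@H]2C=O)OC1(C)C | intermediate
17 | ozonide of 10 (spiro-1,2,4-trioxolane at C7, mixture at the spiro carbon) | O[C@H]1CC[C@]2(C)[C@H](CCC3(OOCO3)[C@H]2COCc4ccccc4)OC1(C)C | intermediate (not isolated)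
18 | (3S,5aS,6R,9aS)-6-[(benzyloxy)methyl]-3-hydroxy-2,2,5a-trimethyloctahydro-1-benzoxepin-7(2H)-one | O[C@H]1CC[C@]2(C)[C@H](CCC(=O)[C@H]2COCc3ccccc3)OC1(C)C | intermediate
19 | (3S,5aS,6R,7R,9aS)-6-[(benzyloxy)methyl]-2,2,5a,7-tetramethyldecahydro-1-benzoxepine-3,7-diol | O[C@H]1CC[C@]2(C)[C@H](CC[C@@](C)(O)[C@H]2COCc3ccccc3)OC1(C)C | intermediate
20 | (3S,5aS,6R,7R,9aS)-6-(hydroxymethyl)-2,2,5a,7-tetramethyldecahydro-1-benzoxepine-3,7-diol | O[C@H]1CC[C@]2(C)[C@H](CC[C@@](C)(O)[C@H]2CO)OC1(C)C | intermediate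
21 | (3S,5aS,6S,7R,9aS)-2,2,5a,7-tetramethyl-6-{[(1-phenyl-1H-tetrazol-5-yl)sulfanyl]methyl}decahydro-1-benzoxepine-3,7-diol | O[C@H]1CC[C@]2(C)[C@H](CC[C@@](C)(O)[C@H]2CSc3nnnn3-c4ccccc4)OC1(C)C | intermediate
22 | (3S,5aS,6S,7R,9aS)-2,2,5a,7-tetramethyl-6-{[(1-phenyl-1H-tetrazol-5-yl)sulfonyl]methyl}decahydro-1-benzoxepine-3,7-diol | O[C@H]1CC[C@]2(C)[C@H](CC[C@@](C)(O)[C@H]2CS(=O)(=O)c3nnnn3-c4ccccc4)OC1(C)C | intermediate
23 | 5-({[(3S,5aS,6S,7R,9aS)-2,2,5a,7-tetramethyl-3,7-bis[(triethylsilyl)oxy]decahydro-1-benzoxepin-6-yl]methyl}sulfonyl)-1-phenyl-1H-tetrazole | CC[Si](CC)(CC)O[C@H]1CC[C@]2(C)[C@H](CC[C@@](C)(O[Si](CC)(CC)CC)[C@H]2CS(=O)(=O)c3nnnn3-c4ccccc4)OC1(C)C | intermediate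
24 | (E)-alkene joining half A (C3 acetate, C7 triethylsilyl ether) to half B (C3 and C7 triethylsilyl ethers) | CC(=O)O[C@H]1CC[C@]2(C)[C@H](CC[C@](C)(O[Si](CC)(CC)CC)[C@H]2/C=C/[C@H]2[C@]3(C)CC[C@H](O[Si](CC)(CC)CC)C(C)(C)O[C@H]3CC[C@@]2(C)O[Si](CC)(CC)CC)OC1(C)C | intermediate
25 | saturated ethane-1,2-diyl-linked tris(triethylsilyl) ether monoacetate | CC(=O)O[C@H]1CC[C@]2(C)[C@H](CC[C@](C)(O[Si](CC)(CC)CC)[C@H]2CC[C@H]2[C@]3(C)CC[C@H](O[Si](CC)(CC)CC)C(C)(C)O[C@H]3CC[C@@]2(C)O[Si](CC)(CC)CC)OC1(C)C | intermediate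
26 | (3S,5aS,6S,7S,9aS)-6-{2-[(3S,5aS,6S,7R,9aS)-3,7-dihydroxy-2,2,5a,7-tetramethyldecahydro-1-benzoxepin-6-yl]ethyl}-7-hydroxy-2,2,5a,7-tetramethyldecahydro-1-benzoxepin-3-yl acetate | CC(=O)O[C@H]1CC[C@]2(C)[C@H](CC[C@](C)(O)[C@H]2CC[C@H]2[C@]3(C)CC[C@H](O)C(C)(C)O[C@H]3CC[C@@]2(C)O)OC1(C)C | intermediate
27 | (3S,5aS,6S,7S,9aS)-7-hydroxy-6-{2-[(5aS,6S,7R,9aS)-7-hydroxy-2,2,5a,7-tetramethyl-3-oxodecahydro-1-benzoxepin-6-yl]ethyl}-2,2,5a,7-tetramethyldecahydro-1-benzoxepin-3-yl acetate | CC(=O)O[C@H]1CC[C@]2(C)[C@H](CC[C@](C)(O)[C@H]2CC[C@H]2[C@]3(C)CCC(=O)C(C)(C)O[C@H]3CC[C@@]2(C)O)OC1(C)C | intermediate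
28 | (3S,5aS,6S,7S,9aS)-7-(acetyloxy)-6-{2-[(5aS,6S,7R,9aS)-7-(acetyloxy)-2,2,5a,7-tetramethyl-3-oxodecahydro-1-benzoxepin-6-yl]ethyl}-2,2,5a,7-tetramethyldecahydro-1-benzoxepin-3-yl acetate | CC(=O)O[C@H]1CC[C@]2(C)[C@H](CC[C@](C)(OC(C)=O)[C@H]2CC[C@H]2[C@]3(C)CCC(=O)C(C)(C)O[C@H]3CC[C@@]2(C)OC(C)=O)OC1(C)C | intermediate
29 | CNP0169816.2, (3S,5aS,6S,7S,9aS)-7-(acetyloxy)-6-{2-[(3S,5aS,6S,7R,9aS)-7-(acetyloxy)-3-hydroxy-2,2,5a,7-tetramethyldecahydro-1-benzoxepin-6-yl]ethyl}-2,2,5a,7-tetramethyldecahydro-1-benzoxepin-3-yl acetate | CC(=O)O[C@H]1CC[C@]2(C)[C@H](CC[C@](C)(OC(C)=O)[C@H]2CC[C@H]2[C@]3(C)CC[C@H](O)C(C)(C)O[C@H]3CC[C@@]2(C)OC(C)=O)OC1(C)C | target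

**Totals**

Total step count: 25.
Longest linear sequence: 19 steps (steps 1–7, then 8–13 or 14–19, then 20–25).

**Three steps most likely to fail**

Step 7 (bis-epoxide cascade). The γ-silyl allylic ether of 8 may ionise or lose silicon before the carbocycle closes. The fallback keeps the side-chain carbon at the ester oxidation level, so no ionisable allylic ether is present and no Grignard reagent meets an epoxide. It sets out from 4: Pd(PPh3)4-catalysed coupling with Me3SiCH2MgCl gives methyl (2Z,6E)-7,11-dimethyl-3-[(trimethylsilyl)methyl]dodeca-2,6,10-trienoate F1. Shi epoxidation with the same L-fructose-derived ketone (the ester-conjugated alkene is inert) gives the (6S,7S,10S)-diepoxy ester F2. Me3SiOTf with 2,6-di-tert-butyl-4-methylpyridine at −78 °C then closes both rings through the ester α-carbon of this vinylogous allylsilane to give the bicyclic β,γ-unsaturated methyl ester F3 (C3 trimethylsilyl ether, C7 exocyclic methylene). LiAlH4 reduction with dilute acid work-up gives the bicyclic diol F4, and Ag2O/BnBr benzylates only the primary hydroxyl, coming back to the route at 10.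

Step 20 (Julia–Kocienski union of two hindered partners). If the sulfonyl carbanion enolises the aldehyde instead of adding, the fallback replaces olefination by carbonyl addition and radical deoxygenation. It sets out from 20 and uses 16 unchanged: I2, PPh3 and imidazole give the primary iodide F5; Et3SiOTf/2,6-lutidine gives the bis(triethylsilyl) ether iodide F6. Iodine–lithium exchange (t-BuLi, Et2O, −78 °C), transmetalation with CeCl3 and addition to 16 give the secondary carbinol F7 (epimer mixture at the new carbinol carbon). 1,1'-Thiocarbonyldiimidazole with DMAP gives the imidazolyl thionocarbonate F8, and Barton–McCombie reduction (Bu3SnH, AIBN, toluene, 90 °C) removes the oxygen, coming back to the route at 25.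

Step 25 (ketoreductase on a hindered α-quaternary ketone). If no panel enzyme accepts 28 or the diastereoselectivity is poor, the fallback keeps the cascade-derived carbinol and uses a protecting group instead of the oxidation/reduction pair. It sets out from 26: Et3SiCl and imidazole in DMF silylate only the secondary hydroxyl to give the mono(triethylsilyl) ether diol F9; Ac2O/DMAP/Et3N at 40 °C acetylates both tertiary hydroxyls to give the triacetate silyl ether F10; HF·pyridine removes the silyl group, coming back to the route at 29.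

**Further compounds**

F1 | step 7 | methyl (2Z,6E)-7,11-dimethyl-3-[(trimethylsilyl)methyl]dodeca-2,6,10-trienoate | COC(=O)/C=C(\C[Si](C)(C)C)CC/C=C(\C)CCC=C(C)C
F2 | step 7 | methyl (2Z)-5-[(2S,3S)-3-{2-[(2S)-3,3-dimethyloxiran-2-yl]ethyl}-3-methyloxiran-2-yl]-3-[(trimethylsilyl)methyl]pent-2-enoate | COC(=O)/C=C(\C[Si](C)(C)C)CC[C@@H]1O[C@@]1(C)CC[C@@H]1OC1(C)C
F3 | step 7 | methyl (3S,5aS,6R,9aS)-2,2,5a-trimethyl-7-methylidene-3-[(trimethylsilyl)oxy]decahydro-1-benzoxepine-6-carboxylate | C[Si](C)(C)O[C@H]1CC[C@]2(C)[C@H](CCC(=C)[C@H]2C(=O)OC)OC1(C)C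
F4 | step 7 | (3S,5aS,6R,9aS)-6-(hydroxymethyl)-2,2,5a-trimethyl-7-methylidenedecahydro-1-benzoxepin-3-ol | O[C@H]1CC[C@]2(C)[C@H](CCC(=C)[C@H]2CO)OC1(C)C
F5 | step 20 | (3S,5aS,6S,7R,9aS)-6-(iodomethyl)-2,2,5a,7-tetramethyldecahydro-1-benzoxepine-3,7-diol | O[C@H]1CC[C@]2(C)[C@H](CC[C@@](C)(O)[C@H]2CI)OC1(C)C
F6 | step 20 | {[(3S,5aS,6S,7R,9aS)-6-(iodomethyl)-2,2,5a,7-tetramethyldecahydro-1-benzoxepine-3,7-diyl]bis(oxy)}bis(triethylsilane) | CC[Si](CC)(CC)O[C@H]1CC[C@]2(C)[C@H](CC[C@@](C)(O[Si](CC)(CC)CC)[C@H]2CI)OC1(C)C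
F7 | step 20 | secondary carbinol from addition to 16 (hydroxyl on the linker carbon next to half A, epimer mixture) | CC(=O)O[C@H]1CC[C@]2(C)[C@H](CC[C@](C)(O[Si](CC)(CC)CC)[C@H]2C(O)C[C@H]2[C@]3(C)CC[C@H](O[Si](CC)(CC)CC)C(C)(C)O[C@H]3CC[C@@]2(C)O[Si](CC)(CC)CC)OC1(C)C
F8 | step 20 | O-(1H-imidazole-1-carbothioyl) derivative of F7 | CC(=O)O[C@H]1CC[C@]2(C)[C@H](CC[C@](C)(O[Si](CC)(CC)CC)[C@H]2C(OC(=S)n4ccnc4)C[C@H]2[C@]3(C)CC[C@H](O[Si](CC)(CC)CC)C(C)(C)O[C@H]3CC[C@@]2(C)O[Si](CC)(CC)CC)OC1(C)C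
F9 | step 25 | 26 carrying a triethylsilyl ether on the C3 hydroxyl of half B | CC(=O)O[C@H]1CC[C@]2(C)[C@H](CC[C@](C)(O)[C@H]2CC[C@H]2[C@]3(C)CC[C@H](O[Si](CC)(CC)CC)C(C)(C)O[C@H]3CC[C@@]2(C)O)OC1(C)C
F10 | step 25 | O-triethylsilyl ether of the target (three acetates in place) | CC(=O)O[C@H]1CC[C@]2(C)[C@H](CC[C@](C)(OC(C)=O)[C@H]2CC[C@H]2[C@]3(C)CC[C@H](O[Si](CC)(CC)CC)C(C)(C)O[C@H]3CC[C@@]2(C)OC(C)=O)OC1(C)C
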